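**Retrosynthetic overview**
1. Both rings close together in the last step. The cyclohexene and the cyclopentanone form in the biomimetic intramolecular Diels–Alder reaction (bonds C2–C10 and C3–C7) of the free, unprotected open-chain 5-oxo tetraenoic acid, released in the flask by oxidising its C5 carbinol.
2. Only C6 is set beforehand. The acidic C4 centre is carried as an epimer mixture and funnelled through the matched transition state, so one stereocentre controls all six.
3. C8–C9: Negishi coupling of an E-vinyl iodide with a dienylzinc made by syn-ethylcupration of the enyne from cinnamaldehyde.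
4. C5–C6: chirality transfer from (S)-pent-3-yn-2-yl mesylate through an allenylindium to a racemic aldehyde.
5. C2=C3: Horner–Wadsworth–Emmons reaction of methacrolein, then hydroboration and oxidation to that aldehyde.

Assumption: open-chain compounds carry polyketide numbering (C1 = carboxyl carbon, C12 = PhCH=). A centre written RS and left open in the SMILES is a deliberate epimer mixture. Pent-3-yn-2-one is taken as purchasable.

**Route**

Step 1
Reactants: 1 (E)-cinnamaldehyde
Product: 2 (E)-but-1-en-3-yn-1-ylbenzene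
Conditions: Me3SiCHN2 (1.2 equiv), LiN(iPr)2 (1.2 equiv), THF, −78 °C; add 1; −78 °C → rt
Reagents that add atoms: trimethylsilyldiazomethane, C[Si](C)(C)C=[N+]=[N-]
Why: Colvin rearrangement (aprotic Seyferth–Gilbert-type homologation) turns CHO into C≡CH with loss of Me3SiOLi and N2, leaves the E-alkene untouched, and avoids the methanol conjugate addition that enals suffer under Ohira–Bestmann conditions.

Step 2
Reactants: 3 pent-3-yn-2-one
Product: 4 (S)-pent-3-yn-2-ol
Conditions: RuCl[(S,S)-TsDPEN](p-cymene) (1 mol%), KOH (1 mol%), i-PrOH, 25 °C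
Reagents that add atoms: none
Why: Noyori asymmetric transfer hydrogenation of an ynone, in which the (S,S)-catalyst delivers hydride to one carbonyl face through its six-membered transition state and sets the (S)-carbinol centre (expected ≥97% ee).

Step 3
Reactants: 4 (S)-pent-3-yn-2-ol
Product: 5 (S)-pent-3-yn-2-yl methanesulfonate
Conditions: MsCl, Et3N, CH2Cl2, −78 → 0 °C
Reagents that add atoms: methanesulfonyl chloride, CS(=O)(=O)Cl
Why: O-sulfonylation leaves the C–O bond intact, so the (S) configuration is retained.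

Step 4
Reactants: 6 triethyl 2-phosphonobutyrate; 7 methacrolein
Product: 9 ethyl (2E)-2-ethyl-4-methylpenta-2,4-dienoate, via sodium phosphonate 8 (not isolated)
Conditions: NaH (1.05 equiv), THF, 0 °C; then 7, 0 °C → rt
Reagents that add atoms: none
Why: Horner–Wadsworth–Emmons olefination with a stabilised α-ethyl phosphonate gives the E-trisubstituted enoate (CO2Et trans to C4), the geometry that later places the C2-ethyl group cis to the C3–C4 bond.

Step 5
Reactants: 9 ethyl (2E)-2-ethyl-4-methylpenta-2,4-dienoate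
Product: 11 ethyl (2E,4RS)-2-ethyl-5-hydroxy-4-methylpent-2-enoate, via B-alkyl-9-BBN adduct 10 (not isolated)
Conditions: 9-BBN (1.1 equiv), THF, 0 °C → rt; then 30% H2O2, aq NaHCO3, 0 °C → rt
Reagents that add atoms: hydrogen peroxide, OO
Why: Anti-Markovnikov hydroboration–oxidation occurs only at the terminal 1,1-disubstituted alkene because the trisubstituted enoate alkene is electron-poor and hindered, and C4 is formed racemic on purpose.

Step 6
Reactants: 11 ethyl (2E,4RS)-2-ethyl-5-hydroxy-4-methylpent-2-enoate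
Product: 12 ethyl (2E,4RS)-2-ethyl-4-methyl-5-oxopent-2-enoate
Conditions: Dess–Martin periodinane (DMP, 1.2 equiv), CH2Cl2, 0 °C → rt; used at once
Reagents that add atoms: none
Why: Dess–Martin oxidation is base-free, so the γ-acidic aldehyde does not slip into conjugation, and its epimerisation is harmless because it is racemic.

Step 7
Reactants: 5 (S)-pent-3-yn-2-yl methanesulfonate; 12 ethyl (2E,4RS)-2-ethyl-4-methyl-5-oxopent-2-enoate
Product: 14 ethyl (2E,4RS,5S,6R)-2-ethyl-5-hydroxy-4,6-dimethylnon-2-en-7-ynoate, via (M)-allenylindium 13 (not isolated)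
Conditions: 5 (1.5 equiv), Pd(dppf)Cl2 (5 mol%), InI (1.6 equiv), THF/HMPA 3:1, rt, 1 h
Reagents that add atoms: none
Why: Marshall propargylation, in which zerovalent palladium displaces the mesylate anti (SN2'), monovalent indium takes over the allenyl group with retention, and the allenylindium adds through a cyclic SE2' transition state, so C6 is set as (R) by chirality transfer (net inversion) and C5 anti to it, whichever enantiomer of 12 reacts.

Step 8
Reactants: 14 ethyl (2E,4RS,5S,6R)-2-ethyl-5-hydroxy-4,6-dimethylnon-2-en-7-ynoate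
Product: 16 ethyl (2E,4RS,5S,6R,7E)-2-ethyl-5-hydroxy-8-iodo-4,6-dimethylnona-2,7-dienoate, via vinylstannane 15 (not isolated)
Conditions: Bu3SnH (1.3 equiv, slow addition), PdCl2(PPh3)2 (3 mol%), THF, 0 °C → rt; then I2 (1.3 equiv), 0 °C
Reagents that add atoms: iodine, II
Why: Palladium-catalysed syn-hydrostannation places tin on the less hindered methyl-bearing alkyne carbon C8, away from branched C6, and tin–iodine exchange with retention gives the 7E-vinyl iodide while the trisubstituted enoate stays inert.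

Step 9
Reactants: 2 (E)-but-1-en-3-yn-1-ylbenzene; 16 ethyl (2E,4RS,5S,6R,7E)-2-ethyl-5-hydroxy-8-iodo-4,6-dimethylnona-2,7-dienoate
Product: 19 ethyl (2E,4RS,5R,6R,7E,9E,11E)-2,10-diethyl-5-hydroxy-4,6,8-trimethyl-12-phenyldodeca-2,7,9,11-tetraenoate, via dienylcopper 17 (not isolated), via dienylzinc bromide 18 (not isolated)
Conditions: EtMgBr, CuBr·SMe2, Et2O/Me2S, −45 °C; 2 (2 equiv), −25 °C, 2 h; ZnBr2, THF, −25 °C; cannulate into 16, Pd(OAc)2 (3 mol%), SPhos (6 mol%), THF, 0 °C → rt; keep 19 cold and dark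
Reagents that add atoms: ethylmagnesium bromide, CC[Mg]Br
Why: Normant syn-carbocupration puts ethyl on the internal and copper on the terminal alkyne carbon on the same side, which fixes 9E, and the Negishi coupling proceeds with retention at both alkenes and, under Pd/SPhos catalysis, faster than protonation of the zinc reagent by the free hydroxyl.

Step 10
Reactants: 19 ethyl (2E,4RS,5R,6R,7E,9E,11E)-2,10-diethyl-5-hydroxy-4,6,8-trimethyl-12-phenyldodeca-2,7,9,11-tetraenoate
Product: 20 (2E,4RS,5R,6R,7E,9E,11E)-2,10-diethyl-5-hydroxy-4,6,8-trimethyl-12-phenyldodeca-2,7,9,11-tetraenoic acid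
Conditions: LiOH (5 equiv), THF/MeOH/H2O 3:1:1, rt, dark; 1 M HCl to pH 4, 0 °C
Reagents that add atoms: lithium hydroxide, [Li+].[OH-]
Why: Saponification (BAc2) is done on the still accessible open-chain enoate, because after ring closure the carboxyl lies between two quaternary carbons, and no stereocentre is activated at the carbinol oxidation level.

Step 11
Reactants: 20 (2E,4RS,5R,6R,7E,9E,11E)-2,10-diethyl-5-hydroxy-4,6,8-trimethyl-12-phenyldodeca-2,7,9,11-tetraenoic acid
Product: 23 dinorspiculoic acid A, via keto acid epimer mixture 21 (not isolated), via (4R,6R)-keto acid 22 (not isolated)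
Conditions: DMP (1.3 equiv), CH2Cl2, 0 °C, 45 min; cold SiO2 plug; then PhMe (0.05 M), Et3N (0.2 equiv), BHT (5 mol%), 60 °C, 16 h
Reagents that add atoms: none
Why: Proposed new method: Dess–Martin oxidation unveils the presumed biosynthetic substrate, whose C4–H (alpha to the ketone and vinylogously alpha to the carboxyl) is exchanged by the catalytic ammonium carboxylate far faster than C6–H, so 21 keeps feeding the matched epimer 22, which closes both rings through an endo (carboxyl under the diene), trans-hydrindane intramolecular Diels–Alder transition state in which H6 and H4 eclipse the C8-methyl and C2-ethyl groups (A1,3 strain), so that the fixed (6R) centre dictates the diene face and thereby C7, C3, C2 and C10, the all-E geometry is carried suprafacially into the cis-diethyl pair of vicinal quaternary carbons, and C4 ends in the thermodynamically preferred all-trans cyclopentanone array; the closest known reaction types are tandem oxidation/intramolecular Diels–Alder reactions of trienols and dynamic kinetic resolutions of alpha-labile ketones.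

**Compound list**

| No. | Name | SMILES | Role |
|---|---|---|---|
| 1 | (E)-cinnamaldehyde | O=C/C=C/c1ccccc1 | starting material |
| 2 | (E)-but-1-en-3-yn-1-ylbenzene | C#C/C=C/c1ccccc1 | intermediate |
| 3 | pent-3-yn-2-one | CC#CC(C)=O | starting material |
| 4 | (S)-pent-3-yn-2-ol | CC#C[C@H](C)O | intermediate |
| 5 | (S)-pent-3-yn-2-yl methanesulfonate | CC#C[C@H](C)OS(C)(=O)=O | intermediate |
| 6 | triethyl 2-phosphonobutyrate | CCOC(=O)C(CC)P(=O)(OCC)OCC | starting material |
| 7 | methacrolein | C=C(C)C=O | starting material |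
| 8 | sodium salt of 6 (phosphonate carbanion) | [Na+].CCOC(=O)[C-](CC)P(=O)(OCC)OCC | intermediate |
| 9 | ethyl (2E)-2-ethyl-4-methylpenta-2,4-dienoate | C=C(C)/C=C(\CC)C(=O)OCC | intermediate |
| 10 | ethyl (2E)-5-(9-borabicyclo[3.3.1]nonan-9-yl)-2-ethyl-4-methylpent-2-enoate (racemic) | CCOC(=O)/C(CC)=C/C(C)CB1C2CCCC1CCC2 | intermediate |
| 11 | ethyl (2E,4RS)-2-ethyl-5-hydroxy-4-methylpent-2-enoate | CCOC(=O)/C(CC)=C/C(C)CO | intermediate |
| 12 | ethyl (2E,4RS)-2-ethyl-4-methyl-5-oxopent-2-enoate | CCOC(=O)/C(CC)=C/C(C)C=O | intermediate |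
| 13 | (M)-(penta-2,3-dien-2-yl)indium iodide methanesulfonate | [H]C(C)=[C@@]=C(C)[In](I)OS(C)(=O)=O | intermediate |
| 14 | ethyl (2E,4RS,5S,6R)-2-ethyl-5-hydroxy-4,6-dimethylnon-2-en-7-ynoate (5,6-anti, C4 epimers) | CC#C[C@@H](C)[C@@H](O)C(C)/C=C(\CC)C(=O)OCC | intermediate |
| 15 | ethyl (2E,4RS,5S,6R,7E)-2-ethyl-5-hydroxy-4,6-dimethyl-8-(tributylstannyl)nona-2,7-dienoate | CCCC[Sn](CCCC)(CCCC)/C(C)=C/[C@@H](C)[C@@H](O)C(C)/C=C(\CC)C(=O)OCC | intermediate |
| 16 | ethyl (2E,4RS,5S,6R,7E)-2-ethyl-5-hydroxy-8-iodo-4,6-dimethylnona-2,7-dienoate | I/C(C)=C/[C@@H](C)[C@@H](O)C(C)/C=C(\CC)C(=O)OCC | intermediate |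
| 17 | [(1E,3E)-2-ethyl-4-phenylbuta-1,3-dien-1-yl]copper | [Cu]/C=C(CC)/C=C/c1ccccc1 | intermediate |
| 18 | [(1E,3E)-2-ethyl-4-phenylbuta-1,3-dien-1-yl]zinc bromide | Br[Zn]/C=C(CC)/C=C/c1ccccc1 | intermediate |
| 19 | ethyl (2E,4RS,5R,6R,7E,9E,11E)-2,10-diethyl-5-hydroxy-4,6,8-trimethyl-12-phenyldodeca-2,7,9,11-tetraenoate | c1ccccc1/C=C/C(CC)=C/C(C)=C/[C@@H](C)[C@@H](O)C(C)/C=C(\CC)C(=O)OCC | intermediate |
| 20 | (2E,4RS,5R,6R,7E,9E,11E)-2,10-diethyl-5-hydroxy-4,6,8-trimethyl-12-phenyldodeca-2,7,9,11-tetraenoic acid | c1ccccc1/C=C/C(CC)=C/C(C)=C/[C@@H](C)[C@@H](O)C(C)/C=C(\CC)C(=O)O | intermediate |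
| 21 | (2E,4RS,6R,7E,9E,11E)-2,10-diethyl-4,6,8-trimethyl-5-oxo-12-phenyldodeca-2,7,9,11-tetraenoic acid (equilibrating C4 epimers) | c1ccccc1/C=C/C(CC)=C/C(C)=C/[C@@H](C)C(=O)C(C)/C=C(\CC)C(=O)O | intermediate |
| 22 | (2E,4R,6R,7E,9E,11E)-2,10-diethyl-4,6,8-trimethyl-5-oxo-12-phenyldodeca-2,7,9,11-tetraenoic acid | c1ccccc1/C=C/C(CC)=C/C(C)=C/[C@@H](C)C(=O)[C@H](C)/C=C(\CC)C(=O)O | intermediate |
| 23 | dinorspiculoic acid A, (1R,3R,3aS,4S,5R,7aS)-4,5-diethyl-1,3,7-trimethyl-2-oxo-5-[(E)-2-phenylethenyl]-2,3,3a,4,5,7a-hexahydro-1H-indene-4-carboxylic acid | CC[C@@]1(/C=C/c2ccccc2)C=C(C)[C@H]2[C@@H]([C@@H](C)C(=O)[C@@H]2C)[C@]1(CC)C(=O)O | target |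

**Summary**

Total step count: 11. Longest linear sequence: 8 (steps 4, 5, 6, 7, 8, 9, 10, 11).

**Steps most likely to fail**

**Step 11.** The keto acid may isomerise, lose C6 integrity or leak into a cis-fused adduct before it cyclises. The fallback raises the dienophile's reactivity instead of the temperature.
- It sets out from 19. iBu2AlH (CH2Cl2, −78 °C) reduces the ester to the tetraene diol F1.
- DMP (2.6 equiv) oxidises both carbinols at once to the keto enal F2. As an enal it should epimerise at C4 and cyclise at or below room temperature (Me2AlCl at −40 °C if needed) to the bicyclic keto aldehyde F3.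
- Pinnick oxidation (NaClO2, NaH2PO4, 2-methylbut-2-ene, t-BuOH/H2O) comes back to the route at 23.
- This costs one more step.

**Step 9.** The conjugated, rather acidic enyne may be metalated or ethylcuprated with poor regiochemistry. The fallback drops the carbometalation and builds C9–C12 by olefin chemistry.
- It sets out from 16. A Heck reaction with 2-ethylacrolein (Pd(OAc)2, Bu4NCl, NaHCO3, DMF, 40 °C) gives the dienal F4.
- A Horner–Wadsworth–Emmons reaction with diethyl benzylphosphonate (NaH, THF, 0 °C) installs the E-styryl end and comes back at 19.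

**Step 7.** Aldehyde 12 may slip into conjugation or enolise before it is captured. The fallback avoids a γ-acidic aldehyde and installs the enoate afterwards.
- It sets out from 5. Under the same Pd(dppf)Cl2/InI conditions 5 adds to purchasable (R)-3-(tert-butyldimethylsilyloxy)-2-methylpropanal F5 to give the silyl ether adduct F6.
- Bu4NF frees the alkynyl diol F7. TEMPO/PhI(OAc)2 oxidises only the primary carbinol to the hydroxy aldehyde F8.
- A Wittig reaction with Ph3P=C(Et)CO2Et gives ethyl (2E,4R,5S,6R)-2-ethyl-5-hydroxy-4,6-dimethylnon-2-en-7-ynoate F9, the single 4R epimer, which comes back to the route at 14.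
- As a bonus, step 11 then no longer depends on C4 equilibration.

**Further compounds**

F1 | step 11 | (2E,4RS,5R,6R,7E,9E,11E)-2,10-diethyl-4,6,8-trimethyl-12-phenyldodeca-2,7,9,11-tetraene-1,5-diol | c1ccccc1/C=C/C(CC)=C/C(C)=C/[C@@H](C)[C@@H](O)C(C)/C=C(\CC)CO
F2 | step 11 | (2E,4RS,6R,7E,9E,11E)-2,10-diethyl-4,6,8-trimethyl-5-oxo-12-phenyldodeca-2,7,9,11-tetraenal | c1ccccc1/C=C/C(CC)=C/C(C)=C/[C@@H](C)C(=O)C(C)/C=C(\CC)C=O
F3 | step 11 | (1R,3R,3aS,4S,5R,7aS)-4,5-diethyl-1,3,7-trimethyl-2-oxo-5-[(E)-2-phenylethenyl]-2,3,3a,4,5,7a-hexahydro-1H-indene-4-carbaldehyde | CC[C@@]1(/C=C/c2ccccc2)C=C(C)[C@H]2[C@@H]([C@@H](C)C(=O)[C@@H]2C)[C@]1(CC)C=O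
F4 | step 9 | ethyl (2E,4RS,5R,6R,7E,9E)-2-ethyl-10-formyl-5-hydroxy-4,6,8-trimethyldodeca-2,7,9-trienoate | O=C/C(CC)=C/C(C)=C/[C@@H](C)[C@@H](O)C(C)/C=C(\CC)C(=O)OCC
F5 | step 7 | (R)-3-(tert-butyldimethylsilyloxy)-2-methylpropanal | O=C[C@H](C)CO[Si](C)(C)C(C)(C)C
F6 | step 7 | (2R,3R,4R)-1-(tert-butyldimethylsilyloxy)-2,4-dimethylhept-5-yn-3-ol | CC#C[C@@H](C)[C@@H](O)[C@H](C)CO[Si](C)(C)C(C)(C)C
F7 | step 7 | (2R,3R,4R)-2,4-dimethylhept-5-yne-1,3-diol | CC#C[C@@H](C)[C@@H](O)[C@H](C)CO
F8 | step 7 | (2S,3R,4R)-3-hydroxy-2,4-dimethylhept-5-ynal | CC#C[C@@H](C)[C@@H](O)[C@H](C)C=O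
F9 | step 7 | ethyl (2E,4R,5S,6R)-2-ethyl-5-hydroxy-4,6-dimethylnon-2-en-7-ynoate | CC#C[C@@H](C)[C@@H](O)[C@H](C)/C=C(\CC)C(=O)OCC
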